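Conventions used throughout: the ring is numbered C1 (OAc), C2 (OH), C3 (OH), C4=C5, C6 (OBz); C7 is the exocyclic carbon on C5 and On is the oxygen on Cn. β is the face of O1 and O2, α the opposite face. Compounds 1–5 carry shikimate names; shikimate C3, C4, C5, C6, C1, C2 and the carboxyl carbon become C1, C2, C3, C4, C5, C6 and C7.

Assumption: commercial (−)-shikimic acid is the natural (3R,4S,5R) enantiomer, whose C3 and C4 pass unchanged into C1 and C2 of the target.

## The problem

The target is a single cyclohexene ring (C1–C6, alkene C4=C5) with one exocyclic carbon, C7, on C5. No rings have to be fused, so the work lies in placing oxygen on C1, C2, C3, C6 and C7 and in giving each oxygen its own state: acetate on O1, free hydroxyl on O2 and O3, benzoate on O6 and O7. The four stereocentres are contiguous: O1 and O2 are cis (β), while O3 and O6 both lie on the α face, trans to their saturated neighbours and cis-1,4 to each other across the alkene. In this numbering the configuration is 1S,2S,3R,6S. A C1/C2 cis-diol tied into a cis-fused ketal can be bought and can then steer both remaining centres, because it blocks one face of anything planar built on C3–C6. The reverse order, with C3 and C6 directing C1/C2, would still leave the absolute configuration to be found elsewhere.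

The finished molecule is fragile. Two of its three esters are allylic and ionisable, each ester has a hydroxyl nearby so that base invites acyl migration (O1→O2→O3, O6→O1), and the trisubstituted alkene rules out hydrogenolytic deprotection. Acylation therefore has to come late, on oxygens that are already told apart, and the last deprotection has to be acidic or neutral.

The feature that opens the key step is the pair C3–O/C6–O. Two oxygens on one face at the two ends of the C4=C5 alkene are what a two-oxygen dienophile leaves when it adds suprafacially to a C3=C4–C5=C6 diene. That diene, with its C1/C2 cis-diol and C7 at the carboxyl level, is shikimic acid less one molecule of water.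

## Retrosynthesis

**O1–acetyl bond (16 ⇒ 13 + 14, through 15).** The acetate is the most migration-prone group and is therefore cut first. Removing it gives triol 13, whose three hydroxyls differ in geometry: O1/O2 are cis, O2/O3 trans. Trimethyl orthoacetate 14 can exploit this by closing the cyclic orthoester 15 on the cis pair; acid opening then has to deliver the acyl group to the axial oxygen, O1. Direct acetylation of 13 would have no such bias, which is why the orthoester cut is preferred to a plain esterification.

**Ketal and silyl ether (13 ⇒ 12).** The O1/O2 isopropylidene ketal and the O3 silyl ether of 12 are both acid-labile, so one aqueous-acid step can expose all three hydroxyls. The forward reaction must leave two benzoates, one of them allylic and secondary, untouched and must not move them; acid, not base or fluoride, meets this.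

**Two benzoyl C–O bonds (12 ⇒ 10 + 11).** Cutting both benzoates at once leads to diol 10 and benzoyl chloride 11. In 10 the only free hydroxyls are O6 and O7, so exhaustive acylation needs no selectivity. Introducing the benzoates singly would add steps without gain.

**C7 oxidation level and O3 protection (10 ⇒ 9 ⇒ 8).** C7 is taken back to the methyl ester 9, which iBu2AlH reduces while the benzoates are not yet present. The silyl group on O3 is taken back to the free ene-diol 8. This is the one point where two similar secondary allylic hydroxyls must be distinguished: O3 is flanked by a vinylic hydrogen, O6 by the ester-bearing C5, and the forward silylation has to read that difference. Keeping C7 as an ester until here is what makes the difference large.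

**C3–O and C6–O (8 ⇒ 7 ⇒ 6).** The cis-ene-1,4-diol 8 is the reduction product of endoperoxide 7, and 7 is the [4+2] adduct of singlet oxygen with diene ester 6. This cut removes two stereocentres and two C–O bonds in one step and leaves a precursor with only the C1/C2 ketal as stereochemical information. The alternatives at this point are stepwise allylic oxidation at C6 with alkene transposition, or epoxide chemistry; each sets the two centres separately, so the cycloaddition is preferred. The forward step must add oxygen only to the α face; the cis-fused ketal is there to enforce that.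

**C3=C4 alkene (6 ⇒ 5 ⇒ 4).** The second alkene of 6 is formed by elimination of triflate 5, made from alcohol 4. The C5 hydroxyl of shikimic acid already has the configuration C3 finally needs, but keeping it would require a separate oxidation at C6 and a shift of the alkene. Giving it up for the diene lets one cycloaddition install both oxygens with the alkene already in place. The forward elimination must stop at the diene and not go on to an arene.

**Ketal and methyl ester (4 ⇒ 2 + 3 ⇒ 1).** Ketal 4 comes from methyl shikimate 2 and 2,2-dimethoxypropane 3, and 2 from shikimic acid 1. Only the cis-3,4-diol can form the cis-fused dioxolane, so the hydroxyl to be eliminated is singled out without effort.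

## Roads not taken

Alternative 1: The ring would be cut at C3–C4 and closed by an intramolecular aldol. L-Rhamnose A1 would be carried to the tribenzyl keto-aldehyde A2 (2,3,4-tri-O-benzyl-6-deoxy-L-lyxo-hexos-5-ulose). Proline, in whichever enantiomer leads to the drawn C3 configuration, would convert its methyl ketone into an enamine whose carbon, the future C4, adds to the aldehyde, the future C3. The product would be the β-hydroxy cyclohexanone A3, with the ketone at C5 and the new carbinol at C3.
- Merits: all six ring carbons and three of the four stereocentres (C6, C1, C2) come from a cheap sugar, the carbocycle is made under mild organocatalysis, and O3 arrives with the ring.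
- Weak points: C7 is missing and would have to be added at the C5 ketone with regiocontrolled formation of C4=C5. A3 can lose water across C3–C4, and its α- and β-benzyloxy groups can eliminate. The C3 configuration rests on catalyst–substrate matching.
- Protecting groups: O1, O2 and O6 carry the same benzyl ether although they must end as acetate, hydroxyl and benzoate, and benzyl ethers cannot be removed by hydrogenolysis next to the C4=C5 alkene. A ketal on the sugar cis-diol would mend this last point, but not the others.
- Comparison: the chosen plan starts with C7 in place, has O1/O2 masked together and separately from everything else, and sets C3 and C6 in one step. Alternative 1 is its equal only in drawing on the chiral pool.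

Alternative 2: The cut is the C6–O bond together with a one-carbon ring expansion. A cyclopentene A5 carrying the O1/O2 ketal and the O3 silyl ether, made from D-ribose A4, would take up dibromocarbene to give the ring-fused gem-dibromocyclopropane A6 (either cyclopropane face serves). AgO2CPh would ionise A6; electrocyclic opening of the C4–C6 bond gives a 2-bromocyclohexenyl cation, and benzoate capture at C6 would give the bromocyclohexenyl benzoate A7.
- Merits: this road is better than the chosen one in how it distinguishes O6 from O3. The benzoate lands on O6 in the key step while O3 is already silylated, so no selective silylation is needed, and the vinyl bromide marks C5 for attachment of C7.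
- Weak points: the allyl cation has two termini, C4 and C6, whose surroundings (a silyloxy-bearing C3 against a ketal-bearing C1) differ too little to guarantee capture at C6, and the face of capture at C6 is controlled only by the neighbouring ketal oxygen.
- Attaching C7: the vinyl bromide sits next to an allylic benzoate, which zerovalent palladium can ionise and which does not survive halogen–metal exchange.
- Length: A5 is itself several steps from A4.
- Comparison: the chosen plan has C7 present from the first compound, and its two C–O bonds form with fixed relative configuration. It accepts one selective silylation (step 7) as the price.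

Alternative 3: The cut is at C2–C3 and C1–C6. Methyl coumalate A8 and 2,2-dimethyl-1,3-dioxole A9 would combine in a [4+2] cycloaddition; the bridged lactone then loses CO2 to give the diene ester A10, which has the constitution of 6.
- Merits: in step economy to the diene this road is better, two operations from achiral bulk materials against four steps from 1, and it is independent of a natural-product supply.
- Weak points: A10 is formed racemic, since neither partner is chiral and an enantioselective version of this pairing cannot be taken for granted. The temperature needed to expel CO2 is one at which such dienes lose the acetal oxygen and aromatise or add a second dienophile.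
- Comparison: the chosen plan sets against the shorter access the certain absolute configuration of 6 from 1 and conditions that never exceed room temperature once the diene exists. From A10 onward the two roads would be identical.

Key step: step 5

## Route

Step 1
Reactants: 1 (−)-shikimic acid
Product: 2 methyl shikimate
Conditions: MeOH, CSA (0.1 equiv), reflux
Reagents that add atoms: methanol, CO
Why: Fischer esterification of the conjugated acid in excess methanol; the three secondary hydroxyls and all stereocentres are untouched.

Step 2
Reactants: 2 methyl shikimate; 3 2,2-dimethoxypropane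
Product: 4 methyl 3,4-O-isopropylidene shikimate
Conditions: Me2C(OMe)2, TsOH·H2O (cat.), acetone, rt
Reagents that add atoms: 2,2-dimethoxypropane (3), COC(C)(C)OC
Why: Acid-catalysed transketalisation; only the cis-3,4-diol can close a cis-fused dioxolane, so the trans-disposed 5-hydroxyl stays free for activation.

Step 3
Reactants: 4 methyl 3,4-O-isopropylidene shikimate
Product: 5 methyl 3,4-O-isopropylidene-5-O-(trifluoromethanesulfonyl)shikimate
Conditions: Tf2O, pyridine, CH2Cl2, −20 °C
Reagents that add atoms: trifluoromethanesulfonic anhydride, O=S(=O)(OS(=O)(=O)C(F)(F)F)C(F)(F)F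
Why: O-Sulfonylation of the only free hydroxyl with retention at carbon; the triflate leaves under conditions mild enough for the sensitive diene and is carried on without chromatography.

Step 4
Reactants: 5 methyl 3,4-O-isopropylidene-5-O-(trifluoromethanesulfonyl)shikimate
Product: 6 methyl (3R,4S)-3,4-(isopropylidenedioxy)cyclohexa-1,5-diene-1-carboxylate
Conditions: CsOAc, DMF, 0 °C → rt
Reagents that add atoms: none
Why: Base-induced 1,2-elimination (E2 with E1cB character): the hydrogens on the CH2 between the triflate carbon and the ester-bearing alkene are γ to the ester and vinylogously acidic, so acetate removes one and triflate leaves, while attack at carbon is hindered by the neighbouring ketal. No stereocentre is formed and the two ketal centres, the future C1 and C2, are untouched.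

Step 5
Reactants: 6 methyl (3R,4S)-3,4-(isopropylidenedioxy)cyclohexa-1,5-diene-1-carboxylate
Product: 7 methyl 3α,6α-epidioxy-1β,2β-(isopropylidenedioxy)cyclohex-4-ene-5-carboxylate
Conditions: O2 (1 atm), 5,10,15,20-tetraphenylporphyrin (1 mol %), visible light, CH2Cl2, −20 °C
Reagents that add atoms: dioxygen, O=O
Why: Energy transfer from the photoexcited porphyrin converts O2 into singlet oxygen, which acts as a two-atom dienophile and adds in a concerted suprafacial [4+2] manner to the s-cis-locked C3=C4–C5=C6 diene of 6, forming the C3–O and C6–O bonds and moving the alkene to C4=C5. The closest known reaction type is the singlet-oxygen Diels–Alder addition to arene cis-dihydrodiol acetonides (5,6-cis-dioxygenated cyclohexa-1,3-dienes), followed by reduction to the cis-ene-1,4-diol. The only ring closed is the temporary 1,2-dioxane ring of the 2,3-dioxabicyclo[2.2.2]oct-5-ene, made by intermolecular cycloaddition with both ring bonds forming in the same step; it is not a ring of the target and is opened in step 6. The new stereocentres C3 and C6 are necessarily cis to each other because both oxygens arrive on one face, and that face is set by the cis-fused dioxolane on C1/C2, which screens the β face so that oxygen approaches from the α face. Regioselectivity does not arise because the dienophile is symmetric; what is needed is π-facial selectivity, secured by the ketal, and [4+2] in preference to ene-type oxidation, which cisoid cyclohexa-1,3-dienes generally show. The C5 ester lowers the diene HOMO and slows the addition, which is met by low temperature, a solvent in which singlet oxygen is long-lived and extended irradiation, with base excluded so that the peroxide does not isomerise.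

Step 6
Reactants: 7 methyl 3α,6α-epidioxy-1β,2β-(isopropylidenedioxy)cyclohex-4-ene-5-carboxylate
Product: 8 methyl 3α,6α-dihydroxy-1β,2β-(isopropylidenedioxy)cyclohex-4-ene-5-carboxylate
Conditions: thiourea, MeOH, 0 °C → rt
Reagents that add atoms: none
Why: Thiourea reduction of a bicyclic endoperoxide to the cis-ene-1,4-diol: sulfur attacks a peroxide oxygen and only the O–O bond breaks, so C3 and C6 keep their configuration; the neutral medium leaves the enoate and ketal alone.

Step 7
Reactants: 8 methyl 3α,6α-dihydroxy-1β,2β-(isopropylidenedioxy)cyclohex-4-ene-5-carboxylate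
Product: 9 methyl 3α-(tert-butyldimethylsilyloxy)-6α-hydroxy-1β,2β-(isopropylidenedioxy)cyclohex-4-ene-5-carboxylate
Conditions: TBSCl (1.05 equiv), imidazole, DMF, −20 → 0 °C
Reagents that add atoms: tert-butyldimethylsilyl chloride, CC(C)(C)[Si](C)(C)Cl
Why: Kinetic monosilylation of the less hindered allylic hydroxyl: O3 has a vinylic hydrogen as neighbour, whereas O6 lies beside the ester-bearing C5 and is hydrogen-bonded to the ester carbonyl. Selective protection of the hydroxyl remote from the vinylic substituent is established for 2-substituted cyclohex-2-ene-cis-1,4-diols of this kind.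

Step 8
Reactants: 9 methyl 3α-(tert-butyldimethylsilyloxy)-6α-hydroxy-1β,2β-(isopropylidenedioxy)cyclohex-4-ene-5-carboxylate
Product: 10 3α-(tert-butyldimethylsilyloxy)-5-(hydroxymethyl)-1β,2β-(isopropylidenedioxy)cyclohex-4-en-6α-ol
Conditions: iBu2AlH (DIBAL-H, 4 equiv), CH2Cl2, −78 → −20 °C; aq. KNaC4H4O6 work-up
Reagents that add atoms: none
Why: 1,2-Reduction of the α,β-unsaturated ester to the allylic alcohol by excess iBu2AlH, one equivalent being consumed by the free O6–H; silyl ether, ketal and stereocentres are not affected.

Step 9
Reactants: 10 3α-(tert-butyldimethylsilyloxy)-5-(hydroxymethyl)-1β,2β-(isopropylidenedioxy)cyclohex-4-en-6α-ol; 11 benzoyl chloride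
Product: 12 6α-benzoyloxy-5-(benzoyloxymethyl)-3α-(tert-butyldimethylsilyloxy)-1β,2β-(isopropylidenedioxy)cyclohex-4-ene
Conditions: BzCl (3 equiv), pyridine, DMAP (cat.), CH2Cl2, 0 °C → rt
Reagents that add atoms: benzoyl chloride (11), O=C(Cl)c1ccccc1
Why: DMAP-catalysed acylation of the primary O7 and secondary O6 hydroxyls; they are the only free hydroxyls, so exhaustive benzoylation needs no selectivity.

Step 10
Reactants: 12 6α-benzoyloxy-5-(benzoyloxymethyl)-3α-(tert-butyldimethylsilyloxy)-1β,2β-(isopropylidenedioxy)cyclohex-4-ene
Product: 13 6α-benzoyloxy-5-(benzoyloxymethyl)cyclohex-4-ene-1β,2β,3α-triol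
Conditions: TFA/H2O (9:1), 0 °C → rt
Reagents that add atoms: none
Why: Aqueous acid hydrolyses the dioxolane and the allylic silyl ether in one operation while benzoates are stable to it; acid is chosen because it does not promote benzoyl migration from O6 to the newly freed O1.

Step 11
Reactants: 13 6α-benzoyloxy-5-(benzoyloxymethyl)cyclohex-4-ene-1β,2β,3α-triol; 14 trimethyl orthoacetate
Product: 16 1β-acetoxy-6α-benzoyloxy-5-(benzoyloxymethyl)cyclohex-4-ene-2β,3α-diol (the target), via cyclic O1/O2 methyl orthoacetate 15 (not isolated)
Conditions: MeC(OMe)3 (1.5 equiv), CSA (cat.), MeCN, rt; then 80% aq. AcOH, rt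
Reagents that add atoms: trimethyl orthoacetate (14), COC(C)(OC)OC; water, O
Why: Acid-catalysed orthoester exchange ties the cis-vicinal O1/O2 pair into a five-membered cyclic orthoester, which the trans O2/O3 pair cannot close without strain, and mild aqueous acid opens it through the hemiorthoester with kinetic preference for the axial ester, a standard monoacylation of cis-diols on six-membered rings. O1 is the axial oxygen in the half-chair that keeps the O6 benzoate pseudoaxial and clear of the C7 substituent on C5, so the acetate should end on O1 with O2 and O3 free.

## Compound list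

1 | (−)-shikimic acid, (3R,4S,5R)-3,4,5-trihydroxycyclohex-1-ene-1-carboxylic acid | O[C@H]1[C@@H](O)[C@H](O)CC(C(=O)O)=C1 | starting material
2 | methyl shikimate, methyl (3R,4S,5R)-3,4,5-trihydroxycyclohex-1-ene-1-carboxylate | O[C@H]1[C@@H](O)[C@H](O)CC(C(=O)OC)=C1 | intermediate
3 | 2,2-dimethoxypropane | COC(C)(C)OC | starting material
4 | methyl 3,4-O-isopropylidene shikimate (cis-fused ketal on O3/O4, free 5-OH trans to it) | CC1(C)O[C@H]2[C@@H](O1)[C@H](O)CC(C(=O)OC)=C2 | intermediate
5 | methyl 3,4-O-isopropylidene-5-O-(trifluoromethanesulfonyl)shikimate | CC1(C)O[C@H]2[C@@H](O1)[C@H](OS(=O)(=O)C(F)(F)F)CC(C(=O)OC)=C2 | intermediate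
6 | methyl (3R,4S)-3,4-(isopropylidenedioxy)cyclohexa-1,5-diene-1-carboxylate | CC1(C)O[C@H]2[C@@H](O1)C=CC(C(=O)OC)=C2 | intermediate
7 | methyl 3α,6α-epidioxy-1β,2β-(isopropylidenedioxy)cyclohex-4-ene-5-carboxylate (2,3-dioxabicyclo[2.2.2]oct-5-ene, peroxide bridge anti to the dioxolane) | CC1(C)O[C@H]2[C@@H](O1)[C@H]3C=C(C(=O)OC)[C@@H]2OO3 | intermediate
8 | methyl 3α,6α-dihydroxy-1β,2β-(isopropylidenedioxy)cyclohex-4-ene-5-carboxylate | CC1(C)O[C@H]2[C@@H](O1)[C@H](O)C=C(C(=O)OC)[C@@H]2O | intermediate
9 | methyl 3α-(tert-butyldimethylsilyloxy)-6α-hydroxy-1β,2β-(isopropylidenedioxy)cyclohex-4-ene-5-carboxylate | CC1(C)O[C@H]2[C@@H](O1)[C@H](O[Si](C)(C)C(C)(C)C)C=C(C(=O)OC)[C@@H]2O | intermediate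
10 | 3α-(tert-butyldimethylsilyloxy)-5-(hydroxymethyl)-1β,2β-(isopropylidenedioxy)cyclohex-4-en-6α-ol | CC1(C)O[C@H]2[C@@H](O1)[C@H](O[Si](C)(C)C(C)(C)C)C=C(CO)[C@@H]2O | intermediate
11 | benzoyl chloride | O=C(Cl)c1ccccc1 | starting material
12 | 6α-benzoyloxy-5-(benzoyloxymethyl)-3α-(tert-butyldimethylsilyloxy)-1β,2β-(isopropylidenedioxy)cyclohex-4-ene | CC1(C)O[C@H]2[C@@H](O1)[C@H](O[Si](C)(C)C(C)(C)C)C=C(COC(=O)c1ccccc1)[C@@H]2OC(=O)c1ccccc1 | intermediate
13 | 6α-benzoyloxy-5-(benzoyloxymethyl)cyclohex-4-ene-1β,2β,3α-triol | O[C@H]1[C@@H](O)[C@H](O)C=C(COC(=O)c2ccccc2)[C@@H]1OC(=O)c1ccccc1 | intermediate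
14 | trimethyl orthoacetate | COC(C)(OC)OC | starting material
15 | cyclic O1/O2 methyl orthoacetate of 13 (2-methoxy-2-methyl-1,3-dioxolane cis-fused at C1/C2, epimers at the orthoester carbon; O3–H free) | COC1(C)O[C@H]2[C@@H](O1)[C@H](O)C=C(COC(=O)c1ccccc1)[C@@H]2OC(=O)c1ccccc1 | intermediate
16 | 1β-acetoxy-6α-benzoyloxy-5-(benzoyloxymethyl)cyclohex-4-ene-2β,3α-diol, (1S,2S,3R,6S); systematically [(3R,4S,5S,6S)-5-acetoxy-6-benzoyloxy-3,4-dihydroxycyclohex-1-en-1-yl]methyl benzoate | CC(=O)O[C@H]1[C@@H](O)[C@H](O)C=C(COC(=O)c2ccccc2)[C@@H]1OC(=O)c1ccccc1 | target

## Step count and risks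

Total step count: 11. Longest linear sequence: 11 steps (1 → 16); the route is linear.

**Step 5 (key step).** The ester makes the diene electron-poor, so cycloaddition may be slow enough for competing processes to gain ground: thermal dimerisation of the diene, aromatisation by loss of the acetal oxygen, ene-type oxidation. The peroxide may also isomerise to a hydroxy enone (Kornblum–DeLaMare rearrangement) on concentration, since C3–H is γ to the ester. The fallback keeps the same cycloaddition but changes the oxidation level of C7 first, and sets out from 6:
- iBu2AlH reduction should give the dienyl alcohol [(3R,4S)-3,4-(isopropylidenedioxy)cyclohexa-1,5-dien-1-yl]methanol F1.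
- Benzoylation (BzCl, pyridine) gives the dienylmethyl benzoate F2, a more electron-rich diene that already carries the O7 benzoate.
- Sensitised photooxygenation gives the endoperoxide F3, and thiourea the ene-diol F4.
- Silylation of the less hindered O3 gives the silyl ether F5, and benzoylation of O6 returns to the route at 12.

**Step 7.** The two secondary allylic hydroxyls may not be discriminated well enough, leading to silylation at O6 or at both oxygens. The fallback uses ring size instead of steric bias and sets out from 8:
- Excess iBu2AlH gives the triol F6, in which O6 and O7 form a 1,3-diol.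
- tBu2Si(OTf)2 with 2,6-lutidine bridges that pair as the O6,O7-di-tert-butylsilylene F7, leaving O3 as the only free hydroxyl.
- TBSCl and imidazole give the O3-silylated silylene F8.
- HF·pyridine in THF/pyridine at 0 °C cleaves the cyclic dialkoxysilane in preference to the silyl ether and returns to the route at 10.

**Step 11.** The orthoester may open toward O2 if the half-chair with O2 axial is populated, acetyl may be transferred to O3 through an acyclic mixed orthoester, or the acetate may migrate from O1 to O2 on work-up. The fallback masks the other two hydroxyls instead and sets out from 13: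
- Butane-2,3-dione, HC(OMe)3 and CSA in MeOH should bridge the trans-diequatorial O2/O3 pair as the butane-2,3-diacetal F9, leaving O1–H free.
- Ac2O and pyridine give the O1 acetate F10.
- TFA/H2O removes the diacetal and arrives at 16.

**Step 4.** Substitution by acetate at the triflate carbon may compete with elimination, and the base may take the diene on to an arene by loss of the acetal oxygen. The fallback replaces base-induced anti elimination by a neutral syn elimination and sets out from 5:
- PhSeNa (from PhSeSePh and NaBH4 in EtOH) displaces the triflate with inversion to give the 5-epi-phenylselenide F11.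
- H2O2 with pyridine in CH2Cl2 at 0 °C oxidises selenium, and the selenoxide eliminates toward the CH2 group, not toward the oxygen-bearing carbon, returning to the route at 6.

## Further compounds

F1 | step 5 | [(3R,4S)-3,4-(isopropylidenedioxy)cyclohexa-1,5-dien-1-yl]methanol | CC1(C)O[C@H]2[C@@H](O1)C=CC(CO)=C2
F2 | step 5 | [(3R,4S)-3,4-(isopropylidenedioxy)cyclohexa-1,5-dien-1-yl]methyl benzoate | CC1(C)O[C@H]2[C@@H](O1)C=CC(COC(=O)c1ccccc1)=C2
F3 | step 5 | 5-(benzoyloxymethyl)-3α,6α-epidioxy-1β,2β-(isopropylidenedioxy)cyclohex-4-ene | CC1(C)O[C@H]2[C@@H](O1)[C@H]3C=C(COC(=O)c1ccccc1)[C@@H]2OO3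
F4 | step 5 | 5-(benzoyloxymethyl)-1β,2β-(isopropylidenedioxy)cyclohex-4-ene-3α,6α-diol | CC1(C)O[C@H]2[C@@H](O1)[C@H](O)C=C(COC(=O)c1ccccc1)[C@@H]2O
F5 | step 5 | 5-(benzoyloxymethyl)-3α-(tert-butyldimethylsilyloxy)-1β,2β-(isopropylidenedioxy)cyclohex-4-en-6α-ol | CC1(C)O[C@H]2[C@@H](O1)[C@H](O[Si](C)(C)C(C)(C)C)C=C(COC(=O)c1ccccc1)[C@@H]2O
F6 | step 7 | 5-(hydroxymethyl)-1β,2β-(isopropylidenedioxy)cyclohex-4-ene-3α,6α-diol | CC1(C)O[C@H]2[C@@H](O1)[C@H](O)C=C(CO)[C@@H]2O
F7 | step 7 | O6,O7-di-tert-butylsilylene derivative of F6 (O3–H free) | CC1(C)O[C@H]2[C@@H](O1)[C@H](O)C=C3CO[Si](C(C)(C)C)(C(C)(C)C)O[C@H]23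
F8 | step 7 | O3-tert-butyldimethylsilyl ether of F7 | CC1(C)O[C@H]2[C@@H](O1)[C@H](O[Si](C)(C)C(C)(C)C)C=C3CO[Si](C(C)(C)C)(C(C)(C)C)O[C@H]23
F9 | step 11 | O2,O3-butane-2,3-diacetal of 13 (2,3-dimethoxybutane-2,3-diyl bridge, both methoxy groups axial; O1–H free) | O[C@H]1[C@H]2O[C@](C)(OC)[C@@](C)(OC)O[C@@H]2C=C(COC(=O)c3ccccc3)[C@@H]1OC(=O)c1ccccc1
F10 | step 11 | O1-acetate of F9 | CC(=O)O[C@H]1[C@H]2O[C@](C)(OC)[C@@](C)(OC)O[C@@H]2C=C(COC(=O)c3ccccc3)[C@@H]1OC(=O)c1ccccc1
F11 | step 4 | methyl 5-deoxy-5-epi-5-(phenylselanyl)-3,4-O-isopropylidene shikimate (selenium cis to the ketal) | CC1(C)O[C@H]2[C@@H](O1)[C@@H]([Se]c1ccccc1)CC(C(=O)OC)=C2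
A1 | alternative 1 | L-rhamnose (open-chain form) | C[C@H](O)[C@H](O)[C@@H](O)[C@@H](O)C=O
A2 | alternative 1 | 2,3,4-tri-O-benzyl-6-deoxy-L-lyxo-hexos-5-ulose | CC(=O)[C@H](OCc1ccccc1)[C@@H](OCc1ccccc1)[C@@H](OCc1ccccc1)C=O
A3 | alternative 1 | 2,3,4-tris(benzyloxy)-5-hydroxycyclohexanone (ketone at C5, carbinol at C3 of the target numbering) | C1C(=O)[C@H](OCc2ccccc2)[C@@H](OCc2ccccc2)[C@@H](OCc2ccccc2)[C@@H]1O
A4 | alternative 2 | D-ribose (open-chain form) | O=C[C@H](O)[C@H](O)[C@H](O)CO
A5 | alternative 2 | 3α-(tert-butyldimethylsilyloxy)-1β,2β-(isopropylidenedioxy)cyclopent-4-ene (target numbering, C4=C6) | CC1(C)O[C@H]2[C@@H](O1)[C@H](O[Si](C)(C)C(C)(C)C)C=C2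
A6 | alternative 2 | 6,6-dibromobicyclo[3.1.0]hexane carrying the O1/O2 ketal and the O3 silyl ether (cyclopropane drawn anti to the dioxolane) | CC1(C)O[C@H]2[C@@H](O1)[C@H](O[Si](C)(C)C(C)(C)C)[C@H]3[C@@H]2C3(Br)Br
A7 | alternative 2 | 2-bromocyclohex-2-enyl benzoate carrying the O1/O2 ketal and the O3 silyl ether | CC1(C)O[C@H]2[C@@H](O1)[C@H](O[Si](C)(C)C(C)(C)C)C=C(Br)[C@@H]2OC(=O)c1ccccc1
A8 | alternative 3 | methyl coumalate | COC(=O)C1=COC(=O)C=C1
A9 | alternative 3 | 2,2-dimethyl-1,3-dioxole | CC1(C)OC=CO1
A10 | alternative 3 | methyl 3,4-(isopropylidenedioxy)cyclohexa-1,5-diene-1-carboxylate (constitution of 6; the (3R,4S) form is drawn, the thermal route gives the racemate) | CC1(C)O[C@H]2[C@@H](O1)C=CC(C(=O)OC)=C2
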